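The route rests on cutting ring A at C1–C10 (terpenoid numbering, defined below). The target carries, 1,3-diaxial on ring A, the C4 carboxyl carbon C19 and the C10 oxymethylene C20, joined by the δ-lactone. C20 is first used one oxidation level higher, as the carbonyl of an isomeric δ-lactone closed onto a vinyl carbinol at C3 (compound 18). Ireland–Claisen rearrangement of its silyl ketene acetal makes C1–C10 in one operation: it closes ring A, sets the quaternary C10 from the C3 carbinol and releases C20 as an acid, later reduced onto C19. Lactone 18 comes from a Diels–Alder reaction that also builds ring B; ring C is closed last by a cationic cyclisation.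

Key step: step 11

Remarks
- Numbering: ring A = C1–C5, C10; ring B = C5–C10; ring C = C8, C9, C11–C14; C15 = benzylic CH2; C19 = lactone carbonyl on C4; C20 = OCH2 on C10.
- Reading of the target: C20, C19 and the C8 methyl group are β; H5 and H9 are α; at C13 the methyl group is β and OH α; at C14 the benzylic arm is α (axial, cis to the C13 hydroxyl). This is the pattern a Z-alkene gives in a chair cyclisation, hence nerol.
- Assumption: compounds 1, 2, 6, 10 and 12 are purchased; the lipase in step 2 is assumed to show its usual sense for secondary carbinols.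

Step 1
Reactants: 1 methyl 3,3-dimethoxypropanoate; 2 acrolein
Product: 3 methyl 2-(dimethoxymethyl)-3-hydroxypent-4-enoate (all four stereoisomers)
Conditions: LiN(i-Pr)2, THF, −78 °C; then 2, −78 °C; aq. NH4Cl
Reagents that add atoms: none
Why: Aldol addition of the lithium ester enolate to the aldehyde carbon of acrolein (1,2-addition at −78 °C); the carbinol centre is formed racemic and resolved in step 2, and the α-centre is erased in step 3.

Step 2
Reactants: 3 methyl 2-(dimethoxymethyl)-3-hydroxypent-4-enoate
Product: 4 methyl (3S)-2-(dimethoxymethyl)-3-hydroxypent-4-enoate (both C2 epimers)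
Conditions: lipase PS (Burkholderia cepacia), vinyl acetate, t-BuOMe, 30 °C, stopped past half conversion
Reagents that add atoms: none
Why: Lipase-catalysed kinetic resolution by transesterification, in which the enzyme should acylate the (3R)-carbinols (usual rule for secondary alcohols, the branched ester arm being the large group) and leave the (3S)-alcohols of both C2 epimers.

Step 3
Reactants: 4 methyl (3S)-2-(dimethoxymethyl)-3-hydroxypent-4-enoate
Product: 5 methyl (2S,3S)-2-(dimethoxymethyl)-3-hydroxy-2-methylpent-4-enoate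
Conditions: LiN(i-Pr)2 (2.2 equiv), THF, −78 to −40 °C; MeI, DMPU, −78 to −30 °C
Reagents that add atoms: iodomethane CI
Why: Fráter–Seebach alkylation, in which the chelated dianion (lithium alkoxide plus ester enolate) should be methylated on the face opposite the vinyl group of the carbinol carbon, setting the quaternary centre (later C4) as 2S from either C2 epimer.

Step 4
Reactants: 5 methyl (2S,3S)-2-(dimethoxymethyl)-3-hydroxy-2-methylpent-4-enoate; 6 2-(diethoxyphosphoryl)acetic acid
Product: 7 methyl (2S,3S)-3-[2-(diethoxyphosphoryl)acetoxy]-2-(dimethoxymethyl)-2-methylpent-4-enoate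
Conditions: DCC, DMAP (cat.), CH2Cl2, 0 to 23 °C
Reagents that add atoms: none
Why: Steglich esterification of the hindered secondary allylic alcohol, which leaves both stereocentres untouched.

Step 5
Reactants: 7 methyl (2S,3S)-3-[2-(diethoxyphosphoryl)acetoxy]-2-(dimethoxymethyl)-2-methylpent-4-enoate
Product: 9 methyl (2S,3R)-2-ethenyl-3-methyl-6-oxo-3,6-dihydro-2H-pyran-3-carboxylate, via aldehyde 8 (not isolated)
Conditions: CF3CO2H, H2O, CH2Cl2, 0 °C; then LiCl, DBU, MeCN, 23 °C
Reagents that add atoms: none
Why: Acid hydrolysis frees the non-enolisable aldehyde and an intramolecular Horner–Wadsworth–Emmons reaction (LiCl/DBU variant) closes the unsaturated six-membered lactone, whose ring enforces the Z-alkene; no stereocentre is touched.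

Step 6
Reactants: 10 nerol
Product: 11 neryl bromide
Conditions: PBr3, Et2O, −10 °C
Reagents that add atoms: phosphorus tribromide BrP(Br)Br
Why: SN2 conversion of the primary allylic alcohol into the bromide at low temperature, which should keep the Z-alkene.

Step 7
Reactants: 12 2-bromo-1,4-dimethoxybenzene; 11 neryl bromide
Product: 14 2-[(2Z)-3,7-dimethylocta-2,6-dien-1-yl]-1,4-dimethoxybenzene, via aryllithium 13 (not isolated)
Conditions: n-BuLi, THF, −78 °C; CuI (10 mol %); 11, −78 to 0 °C
Reagents that add atoms: none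
Why: Bromine–lithium exchange followed by copper-catalysed SN2 allylation of the aryllithium at the primary allylic carbon, which should keep the Z-alkene (later C13=C14).

Step 8
Reactants: 14 2-[(2Z)-3,7-dimethylocta-2,6-dien-1-yl]-1,4-dimethoxybenzene
Product: 16 (2E,6Z)-8-(2,5-dimethoxyphenyl)-2,6-dimethylocta-2,6-dienal, via allylic alcohol 15 (not isolated)
Conditions: SeO2 (cat.), t-BuOOH, CH2Cl2, 23 °C; then MnO2, CH2Cl2, 23 °C
Reagents that add atoms: tert-butyl hydroperoxide CC(C)(C)OO
Why: Riley-type allylic oxidation (ene reaction, then 2,3-shift) should attack the (E)-methyl group of the terminal trisubstituted alkene, and MnO2 takes the allylic alcohol on to the E-enal without touching the internal Z-alkene.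

Step 9
Reactants: 16 (2E,6Z)-8-(2,5-dimethoxyphenyl)-2,6-dimethylocta-2,6-dienal
Product: 17 2-[(2Z,6E)-3,7-dimethylnona-2,6,8-trien-1-yl]-1,4-dimethoxybenzene
Conditions: Ph3PCH3Br, KN(SiMe3)2, THF, 0 °C
Reagents that add atoms: methyltriphenylphosphonium bromide [Br-].C[P+](c1ccccc1)(c1ccccc1)c1ccccc1
Why: Wittig methylenation of the enal gives the E-configured 2-methyl-1,3-diene (C6=C7–C8=C9) and leaves the other alkenes alone.

Step 10
Reactants: 9 methyl (2S,3R)-2-ethenyl-3-methyl-6-oxo-3,6-dihydro-2H-pyran-3-carboxylate; 17 2-[(2Z,6E)-3,7-dimethylnona-2,6,8-trien-1-yl]-1,4-dimethoxybenzene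
Product: 18 cis-fused vinyl lactone (ring B adduct)
Conditions: EtAlCl2, CH2Cl2, −40 to 0 °C
Reagents that add atoms: none
Why: Lewis-acid promoted Diels–Alder reaction in which the unsubstituted diene terminus C6 should bond to the β-carbon C5 and the substituted terminus C9 to C10 (ortho rule, reinforced by the quaternary C4 beside C5), with endo addition anti to the pseudo-axial C4 methyl group, so that H5, H9 and H10 end up cis.

Step 11
Reactants: 18 cis-fused vinyl lactone
Product: 21 ring A acid (10β-carboxylic acid), via silyl ketene acetal 19 (not isolated), via silyl ester 20 (not isolated)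
Conditions: LiN(i-Pr)2, Me3SiCl, Et3N, THF, −78 °C; PhMe, 110 °C; aq. HCl, THF
Reagents that add atoms: none
Why: The lactone enolate is trapped as silyl ketene acetal 19, an allyl vinyl ether (C10=C20–O–C3–C2=C1), which undergoes a [3,3]-sigmatropic Ireland–Claisen shift that makes C1–C10, breaks O–C3 and leaves C2=C3 and the C20 silyl ester. The closest known reaction type is the Claisen ring contraction of vinyl-substituted lactone ketene acetals to cycloalkenecarboxylic acids. Ring A, a six-membered carbocycle, is closed by the sigmatropic bond formation itself through a boat-like transition state shaped like bicyclo[2.2.2]octane, the only one the six-membered lactone allows. The new quaternary centre C10 is controlled by the C3 carbinol centre: the shift is suprafacial, so C1 is delivered to the face of C10 on which the vinyl group stands, which puts C20 cis to the C4 ester carbon C19 and trans to H5. The step needs enolisation at C10 only and O-silylation; C10–H is the only acidic hydrogen because C4 is quaternary, and Me3SiCl is present during deprotonation.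

Step 12
Reactants: 21 ring A acid
Product: 24 tricyclic C19,C20-lactone, via acyl imidazolide 22 (not isolated), via hydroxy ester 23 (not isolated)
Conditions: CDI, THF, 40 °C; NaBH4, H2O, 0 °C; p-TsOH (cat.), PhMe, 60 °C
Reagents that add atoms: none
Why: The hindered acid is activated as the acyl imidazolide and reduced by NaBH4 to the primary alcohol, which lactonises onto the 1,3-diaxial C4 methyl ester (acid-catalysed transesterification) while the ester and the alkenes are not reduced.

Step 13
Reactants: 24 tricyclic C19,C20-lactone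
Product: 25 quinone of lactone 24
Conditions: (NH4)2Ce(NO3)6, MeCN/H2O, 0 °C
Reagents that add atoms: water O
Why: Oxidative demethylation of the 1,4-dimethoxyarene to the para-quinone, which removes the nucleophilic arene before the cationic step and should spare the isolated alkenes and the lactone.

Step 14
Reactants: 25 quinone of lactone 24
Product: 26 tetracyclic 13α-hydroxy quinone
Conditions: FSO3H, 2-nitropropane, −78 °C; then aq. NaHCO3
Reagents that add atoms: water O
Why: Proton-initiated cation–olefin cyclisation (as in the acid cyclisation of monocyclic homofarnesyl compounds), in which protonation at C7 gives the tertiary C8 cation, C14 of the Z-alkene attacks it through a chair so that the C8 methyl group ends axial (trans ring fusion) and C15 axial, and the C13 cation is captured from the equatorial side (fluorosulfate ion pair, hydrolysed on quench) while the protonated quinone stays inert.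

Step 15
Reactants: 26 tetracyclic 13α-hydroxy quinone
Product: 27 CNP0148621.1
Conditions: H2 (1 atm), Pd/C, EtOAc, 23 °C; work-up under argon
Reagents that add atoms: none
Why: Heterogeneous hydrogenation saturates the cis-disubstituted C2=C3 bond and reduces the quinone to the hydroquinone without forming a stereocentre.

Compound list
1 | methyl 3,3-dimethoxypropanoate | COC(=O)CC(OC)OC | starting material
2 | acrolein | C=CC=O | starting material
3 | methyl 2-(dimethoxymethyl)-3-hydroxypent-4-enoate, all four stereoisomers | COC(=O)C(C(OC)OC)C(O)C=C | intermediate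
4 | methyl (3S)-2-(dimethoxymethyl)-3-hydroxypent-4-enoate, both C2 epimers | COC(=O)C(C(OC)OC)[C@@H](O)C=C | intermediate
5 | methyl (2S,3S)-2-(dimethoxymethyl)-3-hydroxy-2-methylpent-4-enoate | COC(=O)[C@](C)(C(OC)OC)[C@@H](O)C=C | intermediate
6 | 2-(diethoxyphosphoryl)acetic acid | CCOP(=O)(CC(=O)O)OCC | starting material
7 | methyl (2S,3S)-3-[2-(diethoxyphosphoryl)acetoxy]-2-(dimethoxymethyl)-2-methylpent-4-enoate | COC(=O)[C@](C)(C(OC)OC)[C@@H](OC(=O)CP(=O)(OCC)OCC)C=C | intermediate
8 | methyl (2S,3S)-3-[2-(diethoxyphosphoryl)acetoxy]-2-formyl-2-methylpent-4-enoate | COC(=O)[C@](C)(C=O)[C@@H](OC(=O)CP(=O)(OCC)OCC)C=C | intermediate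
9 | methyl (2S,3R)-2-ethenyl-3-methyl-6-oxo-3,6-dihydro-2H-pyran-3-carboxylate (C3 vinyl cis to C4 methyl) | O=C1C=C[C@@](C)(C(=O)OC)[C@H](C=C)O1 | intermediate
10 | nerol | CC(C)=CCC/C(C)=C\CO | starting material
11 | neryl bromide | CC(C)=CCC/C(C)=C\CBr | intermediate
12 | 2-bromo-1,4-dimethoxybenzene | COc1ccc(OC)c(Br)c1 | starting material
13 | (2,5-dimethoxyphenyl)lithium | [Li]c1cc(OC)ccc1OC | intermediate
14 | 2-[(2Z)-3,7-dimethylocta-2,6-dien-1-yl]-1,4-dimethoxybenzene | CC(C)=CCC/C(C)=C\Cc1cc(OC)ccc1OC | intermediate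
15 | (2E,6Z)-8-(2,5-dimethoxyphenyl)-2,6-dimethylocta-2,6-dien-1-ol | OC/C(C)=C/CC/C(C)=C\Cc1cc(OC)ccc1OC | intermediate
16 | (2E,6Z)-8-(2,5-dimethoxyphenyl)-2,6-dimethylocta-2,6-dienal | O=C/C(C)=C/CC/C(C)=C\Cc1cc(OC)ccc1OC | intermediate
17 | 2-[(2Z,6E)-3,7-dimethylnona-2,6,8-trien-1-yl]-1,4-dimethoxybenzene | C=C/C(C)=C/CC/C(C)=C\Cc1cc(OC)ccc1OC | intermediate
18 | cis-fused vinyl lactone: δ-lactone C20(=O)–O–C3H(vinyl)–C4(Me)(CO2Me) fused at C5–C10 to cyclohexene ring B (C7=C8, 8-methyl, C9 side chain); 3α-vinyl, 4α-Me, 4β-CO2Me, 5α-H, 9α-H, 10α-H | O=C1O[C@@H](C=C)[C@](C)(C(=O)OC)[C@@H]2CC=C(C)[C@H](CC/C(C)=C\Cc3cc(OC)ccc3OC)[C@H]12 | intermediate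
19 | trimethylsilyl ketene acetal of 18 (C10=C20) | C[Si](C)(C)OC1=C2[C@@H](CC/C(C)=C\Cc3cc(OC)ccc3OC)C(C)=CC[C@H]2[C@@](C)(C(=O)OC)[C@H](C=C)O1 | intermediate
20 | trimethylsilyl ester of acid 21 | C[Si](C)(C)OC(=O)[C@]12CC=C[C@](C)(C(=O)OC)[C@@H]1CC=C(C)[C@@H]2CC/C(C)=C\Cc1cc(OC)ccc1OC | intermediate
21 | ring A acid: bicyclic diene (C2=C3, C7=C8) with 10β-CO2H, 4β-CO2Me, 4α-Me, 5α-H, 9α-H and the C9 side chain | OC(=O)[C@]12CC=C[C@](C)(C(=O)OC)[C@@H]1CC=C(C)[C@@H]2CC/C(C)=C\Cc1cc(OC)ccc1OC | intermediate
22 | acyl imidazolide of acid 21 | O=C(n1ccnc1)[C@]12CC=C[C@](C)(C(=O)OC)[C@@H]1CC=C(C)[C@@H]2CC/C(C)=C\Cc1cc(OC)ccc1OC | intermediate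
23 | hydroxy ester (10β-CH2OH, 4β-CO2Me) | OC[C@]12CC=C[C@](C)(C(=O)OC)[C@@H]1CC=C(C)[C@@H]2CC/C(C)=C\Cc1cc(OC)ccc1OC | intermediate
24 | tricyclic C19,C20-lactone (rings A and B plus lactone; C2=C3, C7=C8; dimethoxyaryl side chain) | O=C1OC[C@]23CC=C[C@@]1(C)[C@@H]2CC=C(C)[C@@H]3CC/C(C)=C\Cc1cc(OC)ccc1OC | intermediate
25 | quinone of lactone 24 (2-substituted 1,4-benzoquinone) | O=C1OC[C@]23CC=C[C@@]1(C)[C@@H]2CC=C(C)[C@@H]3CC/C(C)=C\CC1=CC(=O)C=CC1=O | intermediate
26 | tetracyclic 13α-hydroxy quinone (ring C closed; 8β-Me, 13β-Me, 13α-OH, 14α-CH2-quinone; C2=C3 still present) | C[C@@]12CC[C@@H]3[C@]4(CC=C[C@]3(C)C(=O)OC4)[C@H]1CC[C@](C)(O)[C@@H]2CC1=CC(=O)C=CC1=O | intermediate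
27 | CNP0148621.1 | C[C@@]12CC[C@@H]3[C@]4(CCC[C@]3(C)C(=O)OC4)[C@H]1CC[C@](C)(O)[C@@H]2Cc1cc(O)ccc1O | target

Total step count: 15. Longest linear sequence: 11 steps (steps 1–5, then 10–15).

Steps most likely to fail

Step 10. The lactone is a sluggish dienophile, so the acid-sensitive triene may be lost to Lewis-acid induced cyclisation or polymerisation before cycloaddition, or the facial and regiochemical preference may be weak. The fallback sets out from 5 and makes the dienophile doubly activated. Acylation with methyl 3-chloro-3-oxopropanoate (pyridine, CH2Cl2, 0 °C) gives the mixed malonate ester F1. Acetal hydrolysis (aq. CF3CO2H) gives the aldehyde F2, and Knoevenagel ring closure (piperidinium acetate, PhH, 60 °C) gives dimethyl (2S,3R)-2-ethenyl-3-methyl-6-oxo-3,6-dihydro-2H-pyran-3,5-dicarboxylate F3. This alkylidene malonate should add triene 17 without a strong Lewis acid (PhMe, 60 °C) to give the C10 methoxycarbonyl adduct F4. Krapcho demethoxycarbonylation (LiCl, wet DMSO, 130 °C) removes the C10 ester and comes back to the route at 18; either C10 epimer serves, since C10 is enolised in step 11.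

Step 11. Deprotonation at the hindered C10 may be slow, the enolate may be silylated on carbon, or the boat transition state may be too crowded by the C4 quaternary centre, so that the ketene acetal decomposes on heating. The fallback sets out from 18 and makes the same bond at the aldehyde level without base. Reduction with i-Bu2AlH (PhMe, −78 °C) gives the lactol F5. Dehydration (MeSO2Cl, Et3N, CH2Cl2, 0 to 40 °C) gives the cyclic enol ether F6, a 2-vinyl-3,4-dihydro-2H-pyran. Heating (xylene, 180 °C, sealed tube) brings about the aliphatic Claisen rearrangement to the ring A aldehyde F7, with the same chirality transfer from C3 to C10. NaBH4 (MeOH, 0 °C) then gives hydroxy ester 23, where the route is rejoined.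

Step 14. The C13 cation may not be captured cleanly by oxygen: loss of H14 would give the tetrasubstituted C13=C14 alkene and erase C14, the ring fusion may come out partly cis, and C13 may be attacked from the wrong face. The fallback sets out from 25 and traps the cation with solvent. Reductive acetylation (Zn, Ac2O, NaOAc, 23 °C) gives the hydroquinone diacetate F8, whose arene is deactivated. Cyclisation in formic acid (HCO2H, 23 °C) captures the C13 cation as the 13α-formate F9. Hydrogenation (H2, Pd/C, EtOAc) gives the 2,3-dihydro compound F10. Methanolysis (K2CO3, MeOH, degassed, 23 °C; then AcOH) removes the formate and both acetates and comes back to the route at 27.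

Further compounds
F1 | step 10 | methyl (2S,3S)-2-(dimethoxymethyl)-3-[(3-methoxy-3-oxopropanoyl)oxy]-2-methylpent-4-enoate | COC(=O)[C@](C)(C(OC)OC)[C@@H](OC(=O)CC(=O)OC)C=C
F2 | step 10 | methyl (2S,3S)-2-formyl-3-[(3-methoxy-3-oxopropanoyl)oxy]-2-methylpent-4-enoate | COC(=O)[C@](C)(C=O)[C@@H](OC(=O)CC(=O)OC)C=C
F3 | step 10 | dimethyl (2S,3R)-2-ethenyl-3-methyl-6-oxo-3,6-dihydro-2H-pyran-3,5-dicarboxylate | O=C1C(C(=O)OC)=C[C@@](C)(C(=O)OC)[C@H](C=C)O1
F4 | step 10 | C10 methoxycarbonyl analogue of adduct 18 | O=C1O[C@@H](C=C)[C@](C)(C(=O)OC)[C@@H]2CC=C(C)[C@H](CC/C(C)=C\Cc3cc(OC)ccc3OC)[C@]12C(=O)OC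
F5 | step 11 | lactol of 18 (C20 hemiacetal, both anomers) | OC1O[C@@H](C=C)[C@](C)(C(=O)OC)[C@@H]2CC=C(C)[C@H](CC/C(C)=C\Cc3cc(OC)ccc3OC)[C@H]12
F6 | step 11 | cyclic enol ether of 18 (C20=C10, 2-vinyl-3,4-dihydro-2H-pyran) | C1=C2[C@@H](CC/C(C)=C\Cc3cc(OC)ccc3OC)C(C)=CC[C@H]2[C@@](C)(C(=O)OC)[C@H](C=C)O1
F7 | step 11 | ring A aldehyde (10β-CHO analogue of acid 21) | O=C[C@]12CC=C[C@](C)(C(=O)OC)[C@@H]1CC=C(C)[C@@H]2CC/C(C)=C\Cc1cc(OC)ccc1OC
F8 | step 14 | hydroquinone diacetate of lactone 24 | O=C1OC[C@]23CC=C[C@@]1(C)[C@@H]2CC=C(C)[C@@H]3CC/C(C)=C\Cc1cc(OC(C)=O)ccc1OC(C)=O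
F9 | step 14 | tetracyclic 13α-formate hydroquinone diacetate (C2=C3 present) | C[C@@]12CC[C@@H]3[C@]4(CC=C[C@]3(C)C(=O)OC4)[C@H]1CC[C@](C)(OC=O)[C@@H]2Cc1cc(OC(C)=O)ccc1OC(C)=O
F10 | step 14 | 2,3-dihydro derivative of F9 | C[C@@]12CC[C@@H]3[C@]4(CCC[C@]3(C)C(=O)OC4)[C@H]1CC[C@](C)(OC=O)[C@@H]2Cc1cc(OC(C)=O)ccc1OC(C)=O
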